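**Retrosynthetic overview**
- Coumarin ring (formed last): Knoevenagel–lactonisation disconnection at C3=C4 and O1–C2 gives an isochromene quinone methide (the ring-closed form of the salicylaldehyde) and a pyranonyl acetic ester.
- Dihydropyranone ring: two-carbon ring expansion of (S)-β-butyrolactone, whose acyl C–O bond is opened by the acetoacetate dianion and re-closed on the new ketone; the lactone stereocentre becomes C2 of the pyranone.
- Arene: formyl and methyl carbons from a 4,6-dibromide by two bromine–lithium exchanges; both side-chain stereocentres from SN2 opening of (2R,3R)-2,3-epoxybutane by a 5-lithiated resorcinol bis-MOM ether, itself from iridium C–H borylation/iodination.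
- Ring order: benzene ring bought (resorcinol); dihydropyranone by ring expansion; isochromene ring formed on MOM removal and opened again in the last step; coumarin lactone ring last.

Assumption: the SMILES is read as (2R,3R) in the hydroxybutyl chain and (S) at the pyranone carbon; 13 and 14 are ring–chain tautomeric and each is drawn in one form.

**Step 1**
Reactants: 1 resorcinol (benzene-1,3-diol)
Product: 2 1,3-bis(methoxymethoxy)benzene
Conditions: NaH (2.4 equiv), MOMCl (2.4 equiv), DMF, 0 °C → rt
Reagents that add atoms: chloromethyl methyl ether (MOMCl), COCCl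
Why: Williamson O-alkylation of the bis-phenoxide masks both phenols as MOM acetals that tolerate base and organolithiums; no stereocentre is involved.

**Step 2**
Reactants: 2 1,3-bis(methoxymethoxy)benzene
Product: 4 1-iodo-3,5-bis(methoxymethoxy)benzene, via aryl pinacol boronate 3 (not isolated)
Conditions: [Ir(OMe)(cod)]2 (1 mol%), dtbpy (2 mol%), B2pin2 (1.0 equiv), THF, 80 °C; evaporate; CuI (10 mol%), 1,10-phenanthroline (20 mol%), KI (1.5 equiv), MeOH/H2O 4:1, air, 80 °C
Reagents that add atoms: potassium iodide, [K+].[I-]; bis(pinacolato)diboron, CC1(C)OB(OC1(C)C)B1OC(C)(C)C(C)(C)O1 (its boryl group is carried only by 3)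
Why: Sterically controlled iridium-catalysed C–H borylation takes the only C–H without an ortho substituent (C5), and copper-catalysed aerobic iododeboronation then replaces boron by iodine at the same carbon; no stereocentre.

**Step 3**
Reactants: 4 1-iodo-3,5-bis(methoxymethoxy)benzene; 5 (2R,3R)-2,3-dimethyloxirane [(2R,3R)-2,3-epoxybutane]
Product: 7 (2R,3R)-3-[3,5-bis(methoxymethoxy)phenyl]butan-2-ol, via aryllithium 6 (not isolated)
Conditions: t-BuLi (2.05 equiv), THF, −78 °C; 5 (1.3 equiv), BF3·OEt2 (1.3 equiv), −78 °C; H2O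
Reagents that add atoms: none
Why: Iodine–lithium exchange followed by BF3-promoted SN2 epoxide opening, in which the aryl group enters with inversion at the attacked carbon while the carbinol carbon keeps its configuration; because the trans-epoxide is C2-symmetric, attack at either carbon gives the same (2R,3R) alcohol.

**Step 4**
Reactants: 7 (2R,3R)-3-[3,5-bis(methoxymethoxy)phenyl]butan-2-ol
Product: 8 (2R,3R)-3-[2,6-dibromo-3,5-bis(methoxymethoxy)phenyl]butan-2-ol
Conditions: NBS (2.1 equiv), MeCN, 0 °C → rt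
Reagents that add atoms: N-bromosuccinimide, O=C1CCC(=O)N1Br
Why: Electrophilic aromatic bromination goes twice to the equivalent positions that are para to one MOM ether and ortho to the other (as in the 4,6-dibromination of 5-alkylresorcinol ethers) and leaves the position between the two ethers; the stereocentres are untouched.

**Step 5**
Reactants: 8 (2R,3R)-3-[2,6-dibromo-3,5-bis(methoxymethoxy)phenyl]butan-2-ol
Product: 13 2-[(2R,3R)-3-hydroxybutan-2-yl]-4,6-bis(methoxymethoxy)-3-methylbenzaldehyde, via bromo aryllithium 9 (not isolated), via bromo methyl arene 10 (not isolated), via methyl aryllithium 11 (not isolated), via lithium hemiaminal 12 (not isolated)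
Conditions: n-BuLi (2.05 equiv), THF, −78 °C; MeI (1.05 equiv), −78 °C; n-BuLi (1.3 equiv), −78 °C; DMF (4 equiv), −78 → 0 °C; aq. NH4Cl
Reagents that add atoms: iodomethane, CI; N,N-dimethylformamide, CN(C)C=O
Why: Sequential bromine–lithium exchange: the two bromides are interchanged by rotation about the aryl–C bond, so exchange of one (after alkoxide formation) and methylation, then exchange of the other and Bouveault formylation with DMF, place CH3 and CHO on either side of the side chain without touching its stereocentres.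

**Step 6**
Reactants: 13 2-[(2R,3R)-3-hydroxybutan-2-yl]-4,6-bis(methoxymethoxy)-3-methylbenzaldehyde
Product: 14 (3R,4R)-8-hydroxy-3,4,5-trimethyl-3,4-dihydro-6H-isochromen-6-one (cis-3,4-dimethyl quinone methide; ring-closed and dehydrated form of the dihydroxy aldehyde)
Conditions: p-TsOH·H2O (0.1 equiv), MeOH, 50 °C
Reagents that add atoms: none
Why: Acid-catalysed acetal exchange removes both MOM groups as dimethoxymethane, and the freed 2,4-dihydroxybenzaldehyde closes with the side-chain hydroxyl to the lactol and loses water to the vinylogous-acid quinone methide, as decarboxycitrinin-type aldehydes do; no bond to a stereocentre is broken.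

**Step 7**
Reactants: 15 methyl acetoacetate (methyl 3-oxobutanoate); 16 (4S)-4-methyloxetan-2-one [(S)-β-butyrolactone]
Product: 19 methyl 2-[(2S)-2-methyl-4-oxo-3,4-dihydro-2H-pyran-6-yl]acetate, via acetoacetate dianion 17 (not isolated), via hydroxy diketo ester 18 (not isolated)
Conditions: LDA (4.4 equiv), 15 (2.2 equiv), THF, 0 °C; 16 (1.0 equiv), −78 → −30 °C; 3 M aq. HCl to pH 1, rt
Reagents that add atoms: none
Why: Proposed new method: the hard γ-carbon of the dilithium dienolate 17 should add to the strained acyl carbon of 16 rather than to its shielded secondary C–O carbon, acyl C–O cleavage then gives the chain-extended δ-alkoxide of 18, and on acidification the freed hydroxyl closes onto the new C3 ketone and loses water, so the lactone oxygen and its untouched (S) stereocentre end up in a ring two carbons larger (net insertion of the enolate C=C into the acyl–O bond, four-membered lactone to six-membered dihydropyranone); the closest known reactions are the Claisen acylation of acetoacetate dianions by esters (Huckin–Weiler) and the acyl-selective opening of β-lactones by ester enolates, followed by the standard acid cyclodehydration of δ-hydroxy-β-diketones.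

**Step 8**
Reactants: 14 (3R,4R)-8-hydroxy-3,4,5-trimethyl-3,4-dihydro-6H-isochromen-6-one; 19 methyl 2-[(2S)-2-methyl-4-oxo-3,4-dihydro-2H-pyran-6-yl]acetate
Product: 21 7-hydroxy-5-[(2R,3R)-3-hydroxybutan-2-yl]-6-methyl-3-[(2S)-2-methyl-4-oxo-3,4-dihydro-2H-pyran-6-yl]-2H-chromen-2-one, via Knoevenagel arylidene ester 20 (not isolated)
Conditions: 19 (1.3 equiv), piperidine (0.2 equiv), AcOH (0.2 equiv), EtOH, 60 °C
Reagents that add atoms: none
Why: Knoevenagel condensation then lactonisation: piperidine opens the quinone methide at C1 to the salicylaldehyde iminium, the doubly activated CH2 of 19 condenses, and the ortho phenol closes onto the methyl ester to give the aromatic coumarin and free the side-chain hydroxyl; neither the (2R,3R) chain nor the (S) pyranone centre takes part in any bond change.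

**Compound list**
1 | resorcinol (benzene-1,3-diol) | Oc1cccc(O)c1 | starting material
2 | 1,3-bis(methoxymethoxy)benzene | COCOc1cccc(OCOC)c1 | intermediate
3 | 2-[3,5-bis(methoxymethoxy)phenyl]-4,4,5,5-tetramethyl-1,3,2-dioxaborolane | COCOc1cc(OCOC)cc(c1)B1OC(C)(C)C(C)(C)O1 | intermediate
4 | 1-iodo-3,5-bis(methoxymethoxy)benzene | COCOc1cc(I)cc(OCOC)c1 | intermediate
5 | (2R,3R)-2,3-dimethyloxirane | C[C@H]1O[C@@H]1C | starting material
6 | [3,5-bis(methoxymethoxy)phenyl]lithium | [Li]c1cc(OCOC)cc(OCOC)c1 | intermediate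
7 | (2R,3R)-3-[3,5-bis(methoxymethoxy)phenyl]butan-2-ol | COCOc1cc(OCOC)cc(c1)[C@@H](C)[C@@H](C)O | intermediate
8 | (2R,3R)-3-[2,6-dibromo-3,5-bis(methoxymethoxy)phenyl]butan-2-ol | COCOc1cc(OCOC)c(Br)c(c1Br)[C@@H](C)[C@@H](C)O | intermediate
9 | lithium (2R,3R)-3-[2-bromo-6-lithio-3,5-bis(methoxymethoxy)phenyl]butan-2-olate | COCOc1cc(OCOC)c(Br)c(c1[Li])[C@@H](C)[C@@H](C)O[Li] | intermediate
10 | lithium (2R,3R)-3-[2-bromo-3,5-bis(methoxymethoxy)-6-methylphenyl]butan-2-olate | COCOc1cc(OCOC)c(Br)c(c1C)[C@@H](C)[C@@H](C)O[Li] | intermediate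
11 | lithium (2R,3R)-3-[2-lithio-3,5-bis(methoxymethoxy)-6-methylphenyl]butan-2-olate | COCOc1cc(OCOC)c([Li])c(c1C)[C@@H](C)[C@@H](C)O[Li] | intermediate
12 | lithium (2R,3R)-3-{2-[(dimethylamino)(lithiooxy)methyl]-3,5-bis(methoxymethoxy)-6-methylphenyl}butan-2-olate (DMF adduct, both epimers at the hemiaminal carbon) | COCOc1cc(OCOC)c(C(O[Li])N(C)C)c(c1C)[C@@H](C)[C@@H](C)O[Li] | intermediate
13 | 2-[(2R,3R)-3-hydroxybutan-2-yl]-4,6-bis(methoxymethoxy)-3-methylbenzaldehyde (in equilibrium with its lactol) | COCOc1cc(OCOC)c(C=O)c(c1C)[C@@H](C)[C@@H](C)O | intermediate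
14 | (3R,4R)-8-hydroxy-3,4,5-trimethyl-3,4-dihydro-6H-isochromen-6-one | CC1=C2[C@@H](C)[C@@H](C)OC=C2C(O)=CC1=O | intermediate
15 | methyl acetoacetate (methyl 3-oxobutanoate) | COC(=O)CC(C)=O | starting material
16 | (4S)-4-methyloxetan-2-one [(S)-β-butyrolactone] | C[C@H]1CC(=O)O1 | starting material
17 | dilithium 1-methoxybuta-1,3-diene-1,3-bis(olate) (acetoacetate dianion) | COC(O[Li])=CC(=C)O[Li] | intermediate
18 | methyl (7S)-7-hydroxy-3,5-dioxooctanoate (formed as its lithium salt, set free on acidification) | COC(=O)CC(=O)CC(=O)C[C@H](C)O | intermediate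
19 | methyl 2-[(2S)-2-methyl-4-oxo-3,4-dihydro-2H-pyran-6-yl]acetate | COC(=O)CC1=CC(=O)C[C@H](C)O1 | intermediate
20 | methyl (2Z)-3-{2,4-dihydroxy-6-[(2R,3R)-3-hydroxybutan-2-yl]-5-methylphenyl}-2-[(2S)-2-methyl-4-oxo-3,4-dihydro-2H-pyran-6-yl]prop-2-enoate | COC(=O)/C(=C\c1c(O)cc(O)c(C)c1[C@@H](C)[C@@H](C)O)C1=CC(=O)C[C@H](C)O1 | intermediate
21 | 7-hydroxy-5-[(2R,3R)-3-hydroxybutan-2-yl]-6-methyl-3-[(2S)-2-methyl-4-oxo-3,4-dihydro-2H-pyran-6-yl]-2H-chromen-2-one | Cc1c(O)cc2oc(=O)c(C3=CC(=O)C[C@H](C)O3)cc2c1[C@@H](C)[C@@H](C)O | target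

**Totals**
Total step count: 8. Longest linear sequence: 7 (steps 1–6, then step 8).

**Steps most likely to fail, with fallbacks**

Step 7 (the proposed ring expansion). The dianion may attack the C–O carbon of the lactone or deprotonate it and trigger elimination to crotonate. The fallback uses known chemistry, sets out from 15 and comes back at 19. Commercial methyl (3S)-3-hydroxybutanoate F1 is silylated (TBSCl, imidazole, DMF) to methyl (3S)-3-[(tert-butyldimethylsilyl)oxy]butanoate F2. This ester acylates dianion 17 in an established Claisen acylation (THF, −78 → 0 °C) to give methyl (7S)-7-[(tert-butyldimethylsilyl)oxy]-3,5-dioxooctanoate F3. TFA in wet CH2Cl2 removes the silyl group, and the liberated 18 cyclodehydrates to 19.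

Step 8 (coumarin formation on the quinone methide). The carbon nucleophile may stop at the 1-substituted isochroman, or 14 may dimerise. The fallback masks the side-chain hydroxyl so that no quinone methide can form; it sets out from 8 and comes back at 21. TBSOTf/2,6-lutidine gives tert-butyl({(2R,3R)-3-[2,6-dibromo-3,5-bis(methoxymethoxy)phenyl]butan-2-yl}oxy)dimethylsilane F4. The two bromine–lithium exchanges of step 5 (MeI, then DMF) give 2-{(2R,3R)-3-[(tert-butyldimethylsilyl)oxy]butan-2-yl}-4,6-bis(methoxymethoxy)-3-methylbenzaldehyde F5. ZnBr2/n-PrSH in CH2Cl2 removes only the aryl MOM groups and gives the free salicylaldehyde 2-{(2R,3R)-3-[(tert-butyldimethylsilyl)oxy]butan-2-yl}-4,6-dihydroxy-3-methylbenzaldehyde F6. Piperidine/AcOH condensation with 19 gives 5-{(2R,3R)-3-[(tert-butyldimethylsilyl)oxy]butan-2-yl}-7-hydroxy-6-methyl-3-[(2S)-2-methyl-4-oxo-3,4-dihydro-2H-pyran-6-yl]-2H-chromen-2-one F7, and HF·pyridine in THF then gives 21.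

Step 5 (one-flask differentiation of the two bromides). Over-exchange or incomplete quenching would give dimethyl, diformyl or reduced by-products. The fallback replaces the second lithiation by electrophilic formylation; it sets out from 7 and comes back at 14. NBS (1.0 equiv) gives (2R,3R)-3-[2-bromo-3,5-bis(methoxymethoxy)phenyl]butan-2-ol F8. n-BuLi (2.1 equiv) then MeI gives (2R,3R)-3-[3,5-bis(methoxymethoxy)-2-methylphenyl]butan-2-ol F9. Acidic methanol gives 5-[(2R,3R)-3-hydroxybutan-2-yl]-4-methylbenzene-1,3-diol F10. Vilsmeier formylation (POCl3, DMF, MeCN; aq. NaOAc) goes para to one hydroxyl and next to the side chain, whose hydroxyl captures the iminium, and hydrolysis gives 14.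

**Further compounds**
F1 | step 7 | methyl (3S)-3-hydroxybutanoate (purchased for the fallback) | C[C@H](O)CC(=O)OC
F2 | step 7 | methyl (3S)-3-[(tert-butyldimethylsilyl)oxy]butanoate | C[C@H](O[Si](C)(C)C(C)(C)C)CC(=O)OC
F3 | step 7 | methyl (7S)-7-[(tert-butyldimethylsilyl)oxy]-3,5-dioxooctanoate | COC(=O)CC(=O)CC(=O)C[C@H](C)O[Si](C)(C)C(C)(C)C
F4 | step 8 | tert-butyl({(2R,3R)-3-[2,6-dibromo-3,5-bis(methoxymethoxy)phenyl]butan-2-yl}oxy)dimethylsilane | COCOc1cc(OCOC)c(Br)c(c1Br)[C@@H](C)[C@@H](C)O[Si](C)(C)C(C)(C)C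
F5 | step 8 | 2-{(2R,3R)-3-[(tert-butyldimethylsilyl)oxy]butan-2-yl}-4,6-bis(methoxymethoxy)-3-methylbenzaldehyde | COCOc1cc(OCOC)c(C=O)c(c1C)[C@@H](C)[C@@H](C)O[Si](C)(C)C(C)(C)C
F6 | step 8 | 2-{(2R,3R)-3-[(tert-butyldimethylsilyl)oxy]butan-2-yl}-4,6-dihydroxy-3-methylbenzaldehyde | Cc1c(O)cc(O)c(C=O)c1[C@@H](C)[C@@H](C)O[Si](C)(C)C(C)(C)C
F7 | step 8 | 5-{(2R,3R)-3-[(tert-butyldimethylsilyl)oxy]butan-2-yl}-7-hydroxy-6-methyl-3-[(2S)-2-methyl-4-oxo-3,4-dihydro-2H-pyran-6-yl]-2H-chromen-2-one | Cc1c(O)cc2oc(=O)c(C3=CC(=O)C[C@H](C)O3)cc2c1[C@@H](C)[C@@H](C)O[Si](C)(C)C(C)(C)C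
F8 | step 5 | (2R,3R)-3-[2-bromo-3,5-bis(methoxymethoxy)phenyl]butan-2-ol | COCOc1cc(OCOC)c(Br)c(c1)[C@@H](C)[C@@H](C)O
F9 | step 5 | (2R,3R)-3-[3,5-bis(methoxymethoxy)-2-methylphenyl]butan-2-ol | COCOc1cc(OCOC)c(C)c(c1)[C@@H](C)[C@@H](C)O
F10 | step 5 | 5-[(2R,3R)-3-hydroxybutan-2-yl]-4-methylbenzene-1,3-diol | Cc1c(O)cc(O)cc1[C@@H](C)[C@@H](C)O
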